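**Retrosynthetic overview**

1. The bromo-oxane is the last ring: bromonium-induced 6-endo etherification of an (S)-linalool-type tertiary alcohol onto the E-trisubstituted alkene of an acyclic dienol side chain.
2. The side chain is joined to the bicyclic core by copper-catalysed coupling of a core CH2MgI reagent with the allylic chloride made from (S)-linalool (this makes the CH2–CH2 link).
3. The core, a 7-oxabicyclo[2.2.1]heptane (locants: C1 and C4 are the methyl-bearing bridgeheads, C2 carries the side chain, C3 the methyl, C5 lies next to C4, O7 is the bridge), is disconnected at C4–C5 and O7–C1. Carbocycle and ether bridge are thus made together by an intramolecular formal (3+2) cycloaddition of a methyl ketone (C4=O7) with a donor-acceptor cyclopropane (C1–C6–C5, two temporary esters on C5).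
4. Enabling feature: in the oxolane ring O7–C1–C6–C5–C4, the fully substituted C1 (methyl, C2, C6) sits 1,3 to C5. C1 can therefore carry the positive end and C5 (as a malonate) the negative end of a ring-opened cyclopropane, and the two-atom tether C2–C3 places the ketone oxygen five atoms from C1. Strain release drives both bonds; the esters are removed afterwards.
5. Stereochemistry: one bought stereocentre [(S)-but-3-yn-2-ol] is relayed by an Ireland–Claisen rearrangement to C2/C3 and from these to C1/C4 in the key step. Ring order: cyclopropane (temporary), then carbocycle plus oxygen bridge, then oxane.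

Key step: step 7

Remark on the chemistry: (S)-(+)-linalool and (S)-but-3-yn-2-ol are taken as commercial materials of high enantiomeric purity, and the cyclopropane intermediate is carried on as the mixture of its two ring epimers because the key step is expected to erase that centre.

**Route**

Step 1
Reactants: 1 (S)-but-3-yn-2-ol; 2 2-bromopropene
Product: 3 (S)-5-methylhex-5-en-3-yn-2-ol
Conditions: Pd(PPh3)2Cl2 (2 mol%), CuI (4 mol%), i-Pr2NH, THF, 25 °C
Reagents that add atoms: none
Why: Sonogashira coupling of a terminal alkyne with a vinyl bromide is reliable for propargylic alcohols and does not touch the carbinol stereocentre.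

Step 2
Reactants: 3 (S)-5-methylhex-5-en-3-yn-2-ol
Product: 4 (2S,3E)-5-methylhexa-3,5-dien-2-ol
Conditions: NaAlH2(OCH2CH2OMe)2, THF, 0 to 25 °C; aq. KNaC4H4O6
Reagents that add atoms: none
Why: Alkoxide-directed trans-hydroalumination of the propargylic alcohol followed by protonolysis should give only the E allylic alcohol, leaving the isopropenyl group and the stereocentre untouched.

Step 3
Reactants: 4 (2S,3E)-5-methylhexa-3,5-dien-2-ol; 5 propanoyl chloride
Product: 6 (2S,3E)-5-methylhexa-3,5-dien-2-yl propanoate
Conditions: pyridine, DMAP (cat.), CH2Cl2, 0 to 25 °C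
Reagents that add atoms: none
Why: DMAP-catalysed acylation is a nucleophilic acyl substitution at the acid chloride, so the C–O bond of the ionisable dienyl carbinol is never broken and its configuration is kept.

Step 4
Reactants: 6 (2S,3E)-5-methylhexa-3,5-dien-2-yl propanoate
Product: 10 (2R,3R,4E)-2-methyl-3-(prop-1-en-2-yl)hex-4-enoic acid, via lithium ester enolate 7 (not isolated), via (E)-silyl ketene acetal 8 (not isolated), via trimethylsilyl ester 9 (not isolated)
Conditions: LiN(i-Pr)2, THF, −78 °C; Me3SiCl, −78 to 25 °C, then 50 °C; aq. HCl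
Reagents that add atoms: none
Why: Ireland–Claisen rearrangement: kinetic deprotonation in THF without a polar additive gives the enolate with methyl trans to O–Li and hence the (E)-ketene acetal, which rearranges through a chair with the carbinol methyl equatorial, so that the (S)-carbinol centre is transferred to the (2R,3R) pair and the new alkene is E.

Step 5
Reactants: 10 (2R,3R,4E)-2-methyl-3-(prop-1-en-2-yl)hex-4-enoic acid
Product: 11 (3R,4R,5E)-3-methyl-4-(prop-1-en-2-yl)hept-5-en-2-one
Conditions: MeLi (2.2 equiv), Et2O, 0 to 25 °C; inverse quench into cold aq. HCl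
Reagents that add atoms: methyllithium, [Li]C
Why: Addition of methyllithium to the lithium carboxylate stops at the dilithium gem-diolate, which gives the methyl ketone only on acidic quench, so neither a tertiary alcohol nor epimerisation of the α-centre is expected.

Step 6
Reactants: 11 (3R,4R,5E)-3-methyl-4-(prop-1-en-2-yl)hept-5-en-2-one; 12 dimethyl diazomalonate
Product: 13 dimethyl 2-methyl-2-[(2E,4R,5R)-5-methyl-6-oxohept-2-en-4-yl]cyclopropane-1,1-dicarboxylate (both epimers at the methyl-bearing ring carbon)
Conditions: Rh2(esp)2 (0.5 mol%), CH2Cl2, 25 °C, slow addition of 12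
Reagents that add atoms: none
Why: Rhodium-carbenoid cyclopropanation with an acceptor/acceptor carbene strongly prefers the accessible 1,1-disubstituted alkene over the 1,2-disubstituted propenyl group and the ketone; the new ring stereocentre is not controlled and need not be.

Step 7
Reactants: 13 dimethyl 2-methyl-2-[(2E,4R,5R)-5-methyl-6-oxohept-2-en-4-yl]cyclopropane-1,1-dicarboxylate
Product: 15 dimethyl (1R,4R,5R,6R)-1,4,6-trimethyl-5-[(1E)-prop-1-en-1-yl]-7-oxabicyclo[2.2.1]heptane-2,2-dicarboxylate (5-endo-propenyl; 6-exo-methyl), via oxolan-2-ylium malonate zwitterion 14 (not isolated)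
Conditions: Sc(OTf)3 (10 mol%), 4 Å molecular sieves, ClCH2CH2Cl, 25 to 60 °C
Reagents that add atoms: none
Why: Sc(OTf)3 binds the two esters and polarises the bond between the ester-bearing carbon and the fully substituted, methyl-bearing cyclopropane carbon; the ketone oxygen opens the ring at that carbocation-like carbon (5-exo-tet) to give the cyclic oxocarbenium malonate 14, and the malonate carbon then adds to the oxocarbenium carbon (6-exo-trig for the carbocycle, aldol-type), which completes the bicycle, with the release of cyclopropane strain driving both bonds. The closest known reaction is the Lewis-acid-catalysed intramolecular (3+2) cross-cycloaddition of cyclopropane-1,1-diesters with tethered aldehydes or ketones, which gives bridged oxa-[n.2.1] skeletons. The two new quaternary centres (C1 and C4 of 15) are tied to each other because the one-atom oxygen bridge can span only one face, so only their sense relative to C5/C6 has to be chosen. That sense is set in the C–C bond formation: the malonate should attack the oxocarbenium face anti to the adjacent C6 methyl, which places that methyl exo (away from the endo ester at C2) and forces the C5 propenyl group endo, as the target requires. The step needs both epimers of 13 to converge and the centre α to the ketone not to epimerise: ionisation at the dialkyl-substituted carbon is expected to be SN1-like and the C–O bond formation reversible, so the configuration of the cyclopropane carbon is erased before the product-determining C–C closure, and the catalyst is a non-basic triflate used near room temperature.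

Step 8
Reactants: 15 dimethyl (1R,4R,5R,6R)-1,4,6-trimethyl-5-[(1E)-prop-1-en-1-yl]-7-oxabicyclo[2.2.1]heptane-2,2-dicarboxylate
Product: 17 (1R,4R,5R,6R)-1,4,6-trimethyl-5-[(1E)-prop-1-en-1-yl]-7-oxabicyclo[2.2.1]heptane-2-carboxylic acid (both C2 epimers), via 2,2-dicarboxylic acid 16 (not isolated)
Conditions: KOH, EtOH–H2O, 85 °C; aq. HCl to pH 2; toluene, 110 °C
Reagents that add atoms: potassium hydroxide, [K+].[OH-]
Why: Saponification of a quaternary malonate that has no α-hydrogen cannot open the ether bridge by β-elimination, and the malonic acid then loses CO2 thermally under acidic, enolate-free conditions; the C2 configuration is irrelevant because this carbon becomes CH2.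

Step 9
Reactants: 17 (1R,4R,5R,6R)-1,4,6-trimethyl-5-[(1E)-prop-1-en-1-yl]-7-oxabicyclo[2.2.1]heptane-2-carboxylic acid
Product: 20 (1R,4R,5S,6R)-5-(hydroxymethyl)-1,4,6-trimethyl-7-oxabicyclo[2.2.1]heptane-2-carboxylic acid (both C2 epimers), via ozonide 18 (not isolated), via 5-formyl acid 19 (not isolated)
Conditions: O3, CH2Cl2, −78 °C; Me2S, −78 to 0 °C; NaBH4, MeOH, 0 °C
Reagents that add atoms: ozone, [O-][O+]=O
Why: Ozonolysis cleaves the only alkene, and immediate borohydride reduction of the α-branched aldehyde should prevent epimerisation at C5 while leaving the carboxylate untouched.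

Step 10
Reactants: 20 (1R,4R,5S,6R)-5-(hydroxymethyl)-1,4,6-trimethyl-7-oxabicyclo[2.2.1]heptane-2-carboxylic acid
Product: 21 [(1R,2S,3R,4S)-1,3,4-trimethyl-7-oxabicyclo[2.2.1]heptan-2-yl]methanol
Conditions: 9-mesityl-10-phenylacridinium tetrafluoroborate (5 mol%), PhSSPh (10 mol%), i-Pr2NEt (20 mol%), CF3CH2OH, blue LEDs, 25 °C
Reagents that add atoms: none
Why: Photoredox hydrodecarboxylation oxidises the carboxylate, CO2 is lost, and the secondary alkyl radical is reduced by hydrogen-atom transfer from thiophenol; the free hydroxyl is tolerated and a β-alkoxyalkyl radical does not fragment.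

Step 11
Reactants: 21 [(1R,2S,3R,4S)-1,3,4-trimethyl-7-oxabicyclo[2.2.1]heptan-2-yl]methanol
Product: 22 (1R,2R,3R,4S)-2-(iodomethyl)-1,3,4-trimethyl-7-oxabicyclo[2.2.1]heptane
Conditions: iodine, PPh3, imidazole, CH2Cl2, 0 to 25 °C
Reagents that add atoms: iodine, [I][I]
Why: Appel-type iodination proceeds by SN2 displacement of the alkoxyphosphonium at a primary carbon, so no stereocentre is involved and the tertiary ethers are inert.

Step 12
Reactants: 23 (S)-(+)-linalool
Product: 24 (2E,6S)-2,6-dimethylocta-2,7-diene-1,6-diol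
Conditions: SeO2 (0.3 equiv), t-BuOOH (2 equiv), salicylic acid (cat.), CH2Cl2, 25 °C
Reagents that add atoms: selenium dioxide, O=[Se]=O (the oxygen it hands over is replaced from tert-butyl hydroperoxide, CC(C)(C)OO)
Why: Allylic oxidation by SeO2 (ene reaction then [2,3]-sigmatropic shift) is selective for the E methyl of a trisubstituted alkene, whereas the vinyl group has no allylic hydrogen and the tertiary carbinol centre is not involved.

Step 13
Reactants: 24 (2E,6S)-2,6-dimethylocta-2,7-diene-1,6-diol
Product: 25 (3S,6E)-8-chloro-3,7-dimethylocta-1,6-dien-3-ol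
Conditions: N-chlorosuccinimide, Me2S, CH2Cl2, −20 to 0 °C
Reagents that add atoms: N-chlorosuccinimide, O=C1CCC(=O)N1Cl
Why: Corey–Kim chlorination converts the primary allylic alcohol into its alkoxysulfonium salt, which chloride displaces by SN2 without allylic transposition, while the hindered tertiary alcohol does not react.

Step 14
Reactants: 22 (1R,2R,3R,4S)-2-(iodomethyl)-1,3,4-trimethyl-7-oxabicyclo[2.2.1]heptane; 25 (3S,6E)-8-chloro-3,7-dimethylocta-1,6-dien-3-ol
Product: 28 (3S,6E)-3,7-dimethyl-9-[(1R,2R,3R,4S)-1,3,4-trimethyl-7-oxabicyclo[2.2.1]heptan-2-yl]nona-1,6-dien-3-ol, via Grignard reagent 26 (not isolated), via chloromagnesium alkoxide 27 (not isolated)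
Conditions: 22, Mg, THF, 40 °C; separately 25, i-PrMgCl (1.0 equiv), THF, −30 °C; combine, Li2CuCl4 (5 mol%), −30 to 0 °C; aq. NH4Cl
Reagents that add atoms: none
Why: Copper-catalysed coupling of a primary alkyl Grignard reagent with a primary allylic chloride in THF should be α-selective (SN2) and keep the E geometry, and forming the alkoxide beforehand with i-PrMgCl means none of 26 is spent on the hydroxyl.

Step 15
Reactants: 28 (3S,6E)-3,7-dimethyl-9-[(1R,2R,3R,4S)-1,3,4-trimethyl-7-oxabicyclo[2.2.1]heptan-2-yl]nona-1,6-dien-3-ol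
Product: 29 dactylopyranoid, (2S,3R,6S)-3-bromo-6-ethenyl-2,6-dimethyl-2-{2-[(1R,2R,3R,4S)-1,3,4-trimethyl-7-oxabicyclo[2.2.1]heptan-2-yl]ethyl}oxane
Conditions: 2,4,4,6-tetrabromocyclohexa-2,5-dien-1-one (TBCO, 1.1 equiv), MeNO2, 0 °C, dark
Reagents that add atoms: 2,4,4,6-tetrabromocyclohexa-2,5-dien-1-one, O=C1C(Br)=CC(Br)(Br)C=C1Br
Why: Bromoetherification: Br+ goes to the electron-rich trisubstituted alkene rather than the vinyl group, and the tertiary hydroxyl opens the bromonium ion anti at the more substituted carbon (6-endo), so the E geometry fixes bromine trans to the side chain at C2/C3; the sense relative to C6 depends on which alkene face is brominated (the target comes from the chair with the C6 vinyl group equatorial), both faces are expected to compete, and the other isomer and any 5-exo oxolane are removed by chromatography.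

**Compound list**

1 | (S)-but-3-yn-2-ol | C[C@H](O)C#C | starting material
2 | 2-bromopropene | CC(Br)=C | starting material
3 | (S)-5-methylhex-5-en-3-yn-2-ol | C[C@H](O)C#CC(C)=C | intermediate
4 | (2S,3E)-5-methylhexa-3,5-dien-2-ol | C[C@H](O)/C=C/C(C)=C | intermediate
5 | propanoyl chloride | CCC(=O)Cl | starting material
6 | (2S,3E)-5-methylhexa-3,5-dien-2-yl propanoate | CCC(=O)O[C@@H](C)/C=C/C(C)=C | intermediate
7 | lithium ester enolate of 6 (methyl trans to O–Li) | C/C=C(\O[C@@H](C)/C=C/C(C)=C)O[Li] | intermediate
8 | (E)-trimethylsilyl ketene acetal of 6 | C/C=C(\O[C@@H](C)/C=C/C(C)=C)O[Si](C)(C)C | intermediate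
9 | trimethylsilyl (2R,3R,4E)-2-methyl-3-(prop-1-en-2-yl)hex-4-enoate | C[Si](C)(C)OC(=O)[C@H](C)[C@@H](/C=C/C)C(C)=C | intermediate
10 | (2R,3R,4E)-2-methyl-3-(prop-1-en-2-yl)hex-4-enoic acid | OC(=O)[C@H](C)[C@@H](/C=C/C)C(C)=C | intermediate
11 | (3R,4R,5E)-3-methyl-4-(prop-1-en-2-yl)hept-5-en-2-one | CC(=O)[C@H](C)[C@@H](/C=C/C)C(C)=C | intermediate
12 | dimethyl diazomalonate (dimethyl 2-diazopropanedioate) | COC(=O)C(=[N+]=[N-])C(=O)OC | starting material
13 | dimethyl 2-methyl-2-[(2E,4R,5R)-5-methyl-6-oxohept-2-en-4-yl]cyclopropane-1,1-dicarboxylate (both epimers at the methyl-bearing ring carbon) | CC(=O)[C@H](C)[C@@H](/C=C/C)C1(C)CC1(C(=O)OC)C(=O)OC | intermediate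
14 | oxolan-2-ylium malonate zwitterion (ring-opened form of 13) | C/C=C/[C@@H]1[C@@H](C)C(C)=[O+][C@]1(C)CC(C(=O)OC)=C([O-])OC | intermediate
15 | dimethyl (1R,4R,5R,6R)-1,4,6-trimethyl-5-[(1E)-prop-1-en-1-yl]-7-oxabicyclo[2.2.1]heptane-2,2-dicarboxylate | C/C=C/[C@@H]1[C@@H](C)[C@]2(C)C(C(=O)OC)(C(=O)OC)C[C@@]1(C)O2 | intermediate
16 | (1R,4R,5R,6R)-1,4,6-trimethyl-5-[(1E)-prop-1-en-1-yl]-7-oxabicyclo[2.2.1]heptane-2,2-dicarboxylic acid | C/C=C/[C@@H]1[C@@H](C)[C@]2(C)C(C(=O)O)(C(=O)O)C[C@@]1(C)O2 | intermediate
17 | (1R,4R,5R,6R)-1,4,6-trimethyl-5-[(1E)-prop-1-en-1-yl]-7-oxabicyclo[2.2.1]heptane-2-carboxylic acid (both C2 epimers) | C/C=C/[C@@H]1[C@@H](C)[C@]2(C)C(C(=O)O)C[C@@]1(C)O2 | intermediate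
18 | ozonide (1,2,4-trioxolane) of 17 | CC1OC(OO1)[C@@H]1[C@@H](C)[C@]2(C)C(C(=O)O)C[C@@]1(C)O2 | intermediate
19 | (1R,4R,5R,6R)-5-formyl-1,4,6-trimethyl-7-oxabicyclo[2.2.1]heptane-2-carboxylic acid (both C2 epimers) | O=C[C@@H]1[C@@H](C)[C@]2(C)C(C(=O)O)C[C@@]1(C)O2 | intermediate
20 | (1R,4R,5S,6R)-5-(hydroxymethyl)-1,4,6-trimethyl-7-oxabicyclo[2.2.1]heptane-2-carboxylic acid (both C2 epimers) | OC[C@@H]1[C@@H](C)[C@]2(C)C(C(=O)O)C[C@@]1(C)O2 | intermediate
21 | [(1R,2S,3R,4S)-1,3,4-trimethyl-7-oxabicyclo[2.2.1]heptan-2-yl]methanol | OC[C@@H]1[C@@H](C)[C@]2(C)CC[C@@]1(C)O2 | intermediate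
22 | (1R,2R,3R,4S)-2-(iodomethyl)-1,3,4-trimethyl-7-oxabicyclo[2.2.1]heptane | IC[C@@H]1[C@@H](C)[C@]2(C)CC[C@@]1(C)O2 | intermediate
23 | (S)-(+)-linalool, (3S)-3,7-dimethylocta-1,6-dien-3-ol | C=C[C@@](C)(O)CCC=C(C)C | starting material
24 | (2E,6S)-2,6-dimethylocta-2,7-diene-1,6-diol | C=C[C@@](C)(O)CC/C=C(\C)CO | intermediate
25 | (3S,6E)-8-chloro-3,7-dimethylocta-1,6-dien-3-ol | C=C[C@@](C)(O)CC/C=C(\C)CCl | intermediate
26 | {[(1R,2R,3R,4S)-1,3,4-trimethyl-7-oxabicyclo[2.2.1]heptan-2-yl]methyl}magnesium iodide | I[Mg]C[C@@H]1[C@@H](C)[C@]2(C)CC[C@@]1(C)O2 | intermediate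
27 | chloromagnesium alkoxide of 25 | C=C[C@@](C)(O[Mg]Cl)CC/C=C(\C)CCl | intermediate
28 | (3S,6E)-3,7-dimethyl-9-[(1R,2R,3R,4S)-1,3,4-trimethyl-7-oxabicyclo[2.2.1]heptan-2-yl]nona-1,6-dien-3-ol | C=C[C@@](C)(O)CC/C=C(\C)CC[C@@H]1[C@@H](C)[C@]2(C)CC[C@@]1(C)O2 | intermediate
29 | dactylopyranoid, (2S,3R,6S)-3-bromo-6-ethenyl-2,6-dimethyl-2-{2-[(1R,2R,3R,4S)-1,3,4-trimethyl-7-oxabicyclo[2.2.1]heptan-2-yl]ethyl}oxane | C=C[C@]1(C)CC[C@@H](Br)[C@](C)(CC[C@@H]2[C@@H](C)[C@]3(C)CC[C@@]2(C)O3)O1 | target

**Step count and risks**

Total step count: 15. Longest linear sequence: 13 steps (steps 1 to 11, then 14 and 15); steps 12 and 13 form the short linalool branch.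

Steps most likely to fail:

Step 7 (key step). What may go wrong: incomplete stereoconvergence of the two cyclopropane epimers, epimerisation α to the ketone before ring closure (the epimer would close to the all-exo isomer), or proton loss from the ring-opened cation. The fallback makes the same two bonds one after the other with known reactions and sets out from 11. A Me2AlCl-promoted carbonyl-ene reaction of the isopropenyl group with paraformaldehyde gives (3R,4R,5E)-4-(4-hydroxybut-1-en-2-yl)-3-methylhept-5-en-2-one F1. Iodine, PPh3 and imidazole convert it into the iodide (3R,4R,5E)-4-(4-iodobut-1-en-2-yl)-3-methylhept-5-en-2-one F2. An intramolecular Barbier reaction with SmI2 in THF then closes the carbocycle to (1S,2R,3R)-1,2-dimethyl-4-methylidene-3-[(1E)-prop-1-en-1-yl]cyclohexan-1-ol F3, the alkylsamarium being expected to add anti to the adjacent methyl. Catalytic p-toluenesulfonic acid in CH2Cl2 protonates the exocyclic alkene and the tertiary hydroxyl closes the ether bridge at the more substituted carbon (the 1,4-cineole type of transannular hydroalkoxylation) to give (1S,2R,3R,4R)-1,2,4-trimethyl-3-[(1E)-prop-1-en-1-yl]-7-oxabicyclo[2.2.1]heptane F4. Ozonolysis with borohydride work-up as in step 9 then gives 21, where the fallback comes back to the route; steps 8 and 10 are not needed on this path.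

Step 15. What may go wrong: poor facial selectivity in bromonium formation, so that the isomer epimeric at both C2 and C3 relative to C6 forms in a similar amount, and competing 5-exo closure to an oxolane. The fallback sets out from 28. Hg(O2CCF3)2 in MeNO2 at 0 °C effects a reversible oxymercuration-cyclisation, which allows the ring size and the two oxane diastereomers to equilibrate; exchange with aqueous NaCl gives the organomercurial, the 3-chloromercurio analogue of dactylopyranoid F5, which is purified at this stage. Brominolysis with bromine and LiBr in pyridine under oxygen, which proceeds with retention at carbon, then gives 29.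

Step 6. What may go wrong: capture of the carbenoid by the ketone oxygen (carbonyl ylide chemistry) or by the propenyl alkene instead of the isopropenyl group. The fallback sets out from 11. Atom-transfer radical addition of dimethyl bromomalonate under visible-light photoredox catalysis (fac-Ir(ppy)3, LiBr, blue LEDs) adds the electrophilic malonyl radical to the terminal carbon of the 1,1-disubstituted alkene only and gives dimethyl 2-{(3R,4R)-2-bromo-2,4-dimethyl-5-oxo-3-[(1E)-prop-1-en-1-yl]hexyl}propanedioate F6. K2CO3 in DMF then closes the three-membered ring by 3-exo-tet displacement from the malonate anion (far more acidic than the ketone α-position) and gives 13.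

Further compounds

F1 | step 7 | (3R,4R,5E)-4-(4-hydroxybut-1-en-2-yl)-3-methylhept-5-en-2-one | CC(=O)[C@H](C)[C@@H](/C=C/C)C(=C)CCO
F2 | step 7 | (3R,4R,5E)-4-(4-iodobut-1-en-2-yl)-3-methylhept-5-en-2-one | CC(=O)[C@H](C)[C@@H](/C=C/C)C(=C)CCI
F3 | step 7 | (1S,2R,3R)-1,2-dimethyl-4-methylidene-3-[(1E)-prop-1-en-1-yl]cyclohexan-1-ol | C/C=C/[C@@H]1[C@@H](C)[C@@](C)(O)CCC1=C
F4 | step 7 | (1S,2R,3R,4R)-1,2,4-trimethyl-3-[(1E)-prop-1-en-1-yl]-7-oxabicyclo[2.2.1]heptane | C/C=C/[C@@H]1[C@@H](C)[C@]2(C)CC[C@@]1(C)O2
F5 | step 15 | 3-chloromercurio analogue of dactylopyranoid (HgCl in place of Br, same configuration) | C=C[C@]1(C)CC[C@@H]([Hg]Cl)[C@](C)(CC[C@@H]2[C@@H](C)[C@]3(C)CC[C@@]2(C)O3)O1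
F6 | step 6 | dimethyl 2-{(3R,4R)-2-bromo-2,4-dimethyl-5-oxo-3-[(1E)-prop-1-en-1-yl]hexyl}propanedioate (both epimers at the bromine-bearing carbon) | CC(=O)[C@H](C)[C@@H](/C=C/C)C(C)(Br)CC(C(=O)OC)C(=O)OC
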